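3 questions stood before me: which flask ends with the longer chains, and how long the chains are in each.

common to all: second end groups 1.05 equiv
- Friday's: first end groups 1.7 M; one-sided end groups 0.026 M; run made earlier
- Tuesday's: first end groups 1.7 M; one-sided end groups 0.034 M; run made earlier
- oak: first end groups 1.7 M; one-sided end groups 0.0170 M; time 40 h
- ash: first end groups 0.60 M; one-sided end groups 0.0170 M; time 40 h

| run | time / h | links / % | first end groups / % |
|---|---|---|---|
| Friday's | 2.00 | 12.6 | 86.5 |
| Friday's | 6.00 | 30.8 | 68.4 |
| Friday's | 12.0 | 47.1 | 51.6 |
| Friday's | 15.0 | 52.3 | 46.0 |
| Friday's | 25.0 | 65.9 | 32.5 |
| Tuesday's | 2.00 | 12.4 | 85.3 |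
| Tuesday's | 6.00 | 30.1 | 67.7 |
| Tuesday's | 12.0 | 45.7 | 50.7 |
| Tuesday's | 15.0 | 52.5 | 45.0 |
| Tuesday's | 25.0 | 63.7 | 33.8 |

(each reading ± 0.5 percentage points)

- which of the two ends with the longer chains by the average number of monomer units in a chain (unreacted monomers counted as chains of one) ("neither" if they lie within 10%) (oak / ash / neither)
- average number of monomer units in a chain (unreacted monomers counted as chains of one) at the end, oak
- average number of monomer units in a chain (unreacted monomers counted as chains of one) at the end, ash

- each monomer carries two end groups and one-sided end groups one, which caps an end: a chain counts once for every two ends that are left, dead ends included; the units are half of the end groups of the two monomers charged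
- the earlier runs were read with a standard deviation of 0.5 percentage points
- what may be going on: first end groups + second end groups -> links; first end groups + one-sided end groups -> capped ends

1. I let X be the average units per chain (the number-average degree of polymerisation), U the units and L the links. Capping leaves the count of ends unchanged, so X = U/(U − L). Per first end group charged, U is 1.025.

2. In Friday's run at 25.0 h, first end groups lost minus links came to 1.60%, about the one-sided charge of 1.53%. So I set capping aside for the slope.

3. The two kinds of end are nearly equal, each at concentration a, and each falls at k times a times a. Then a falls hyperbolically from its charge c, and X = 1 + kct. This is a straight line from 1 with slope kc, and I drew no knee on it before the level below.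

4. At 25.0 h, X read 2.80 on Friday's run and 2.64 on Tuesday's. Their mean gives the link constant k 0.0405 M⁻¹ h⁻¹, the second-order rate constant as read.

5. X crosses 2 at the time constant τ = 1/(kc). For oak τ is 14.5 h, for ash 41.2 h. On this line, ash crosses later than the asked 40 h.

6. At 40 h, I reckoned X as 3.75 for oak and 1.97 for ash, so oak, 90.4% ahead, beyond the margin of 10%.

7. The level comes where links reach the charge less the caps: X of 29.3 for oak and 19.2 for ash. Both levels stand above my reckoned values at 40 h.

The forecast said oak, 3.78 and 1.96, close to mine but not equal, holding that “capping is fast and essentially complete”.

The flask gave oak, with 3.78 in oak and 1.97 in ash.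

    first end groups + second end groups → links (k = 0.0411 M⁻¹ h⁻¹)
    first end groups + one-sided end groups → capped ends (k = 1.37 M⁻¹ h⁻¹)

At the start of ash, link-making used first end groups at 1.1 times the rate of capping. By 13.3 h in ash, the half-life of first end groups by capping was 12000 d, against 39 h for second end groups by link-making. Read backwards on the line, k puts oak's 3.78 at 40.4 h. For the neighbour of ash with 0.36 M of first end groups, k gives 1.58, and that flask gave 1.57.

The readings come from a simulation on assumed constants; noise was put on by code.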